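The vessel is closed, stirred and isothermal, so the falling L in it is the curve to watch.

- summer: L 0.11 M; G 5.5 mM; Z 2.2 mM; the very flask that is asked about, followed so far
- flask: L 0.11 M; G 5.50 mM; Z 2.2 mM; time 20 min

summer run (percent of the L charged)

| time / min | Q / % | L / % |
|---|---|---|
| 0.417 | 3.7 | 94.6 |
| 1.33 | 7.3 | 87.8 |
| 2.00 | 12.4 | 83.4 |
| 3.00 | 18.0 | 76.9 |
| 5.00 | 28.3 | 65.9 |
| 6.00 | 32.4 | 61.1 |

(scatter of a reading: 0.5 percentage points)

- average number of monomer units in a chain (chains begun, living or dead) at 20 min
- part of the L that has reacted at 20 min

- the average divides the monomer in chains by the number of chains begun, living and dead together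
- the earlier runs do not show the number of chains; that part of a forecast is a guess

We replace that curve by its mean slope, the part of the L present that goes each minute, 0.0783 min⁻¹, a pseudo-first-order constant taken from the first and last readings. In our first extreme this slope holds to 20 min and leaves 20.4% of the charge. The error of a mean shows in its halves: the slope is 0.0802 min⁻¹ up to 3.00 min and 0.0767 min⁻¹ after it. In our second extreme that fall goes on at the same pace, so the slope after 6.00 min averages 0.0659 min⁻¹ and leaves 24.3%. One reading moved by 0.5 percentage points could erase that fall, while the second extreme takes it at full value, so we expect c between 75.7% and 79.6%. The readings do not show the number of chains, so we give no dp.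

The forecast gives dp 30 (11 to 42) and c 78% (71% to 83%), and says of the chains: “This part is a guess”.

    L + Z → D + Q (k = 0.846 L mol⁻¹ s⁻¹)
    L + D → Q + D, rate k2*[D]*[L] (k = 0.944 L mol⁻¹ s⁻¹)
    2 Z → X (k = 40.3 L mol⁻¹ s⁻¹)
    G + L → J (k = 0.0916 L mol⁻¹ s⁻¹)
    L → E (k = 6.55 × 10⁻⁵ s⁻¹)

The flask gives c 78.4%, between our extremes, and dp 62.3, twice the forecast. At 20.0 min it holds the living ends D at 0.00123 M. Our slope divided by 0.944 L mol⁻¹ s⁻¹ puts the ends at an estimated 0.00138 M, and with each end counted as one chain begun, the Q of this flask at that time gives an estimated dp of 55.3.

In a neighbour flask, like this one but charged with 0.044 M of L, the same slope leaves 20.9% of the charge at 20 min. That neighbour flask, when computed, keeps 31.5%, with D at 8.03 × 10⁻⁴ M and dp 28.7.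

The earlier runs and the new flask were computed from invented constants, noise included.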